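## Structural features

The target is a flavonol: a 4H-chromen-4-one (ring A fused to the pyranone ring C) with a 4-(3-methylbut-2-enyloxy)phenyl group (ring B) at C2 and an enolic hydroxyl at C3. Ring A is substituted everywhere except C8: hydroxyls at C5 and C7 flank a methoxy group at C6, so three neighbouring oxygens must be told apart and only the middle one is methylated. There is no stereocentre; the demands are regiochemical and chemoselective. The fragile groups are the aryl prenyl ether and the 3-hydroxy-4-pyranone unit. The prenyl alkene is attacked by peracids, halonium sources and hydrogenation catalysts, its allylic C–O bond is cut by acid, and the flavonol anion is degraded by oxygen. The real difficulty is to build the run C5(OH)–C6(OMe)–C7(OH)–C8(H) with its oxygens already differentiated, next to a C3 oxygen, without acid or an electrophilic oxidant late in the route. The key step uses the fact that C5 is bonded to C4a and C6 and that C5–C8 is the ring-opened form of a 2,3-dialkoxycyclobutenone. Its carbonyl carbon becomes C5, its two alkoxy carbons C6 and C7, its sp3 carbon C8, and the O1–C8a=C4a double bond of a preformed 3-oxygenated 2-aryl-4-pyranone supplies the last two ring A carbons.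

## Logic of the disconnections

22 to 20 (through 21). The O3–Si bond and the O7–CH2 bond of two silicon-based protecting groups are cut. Both fall to fluoride, so the end needs one operation and no acid near the prenyl ether; for this reason O3 carries a trialkylsilyl group, not an acetal, from 10 onwards. The gain is a fully masked precursor 20. The demand is that fluoride fragments an aryl 2-silylethyl ether (helped by O7 being a vinylogous carboxylate oxygen) and that air is excluded.

20 to 17 (through 18 and 19). The C4a–C5 bond, and with it ring A, is cut. 20 is an isomer of 17, in which the four carbons C5–C8 already sit in order in a four-membered ring on a finished ring B/C unit. The gain is that ring A, the free C5 hydroxyl and the O6/O7 differentiation come from one isomerisation. The demand is that ring opening to 18 and closure to 19 outrun bimolecular reactions of the ketene, and that the sp3 carbon of 17 carries hydrogen so that C8 stays unsubstituted.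

17 to 10 and 15 (through 16). The C8–C8a bond is cut, giving two fragments of similar size. The demand is twofold: 10 must be metalated at the C–H beside O1, not beside the carbonyl, and the new bond must form at the hydrogen-bearing terminus of the allylic system of 15. Bond formation at the other terminus would place the methoxy group on C8. 17 is washed free of amine and zinc salts before heating, since both would compete for the ketene.

15 to 14. The C–Cl bond is exchanged for a ketal C–OMe bond. 15 ionises too easily to store, whereas 14 is a stable ketal. The demand is a halide exchange that does not dealkylate the product.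

14 to 13. The O–CH2 bond of the silylethyl group on the future O7 is cut. Only one of the three methoxy groups of 13 is a vinylogous ester oxygen, so the exchange is site-specific without any selective reaction on a symmetrical diester. The demand is base catalysis that does not cleave the strained ring.

13 to 11 (through 12). One ring C–H bond and one ketal C–OMe bond are cut. Alkoxy exchange on 11 followed by reduction would give both orders of the two alkoxy groups; reducing first makes the two methoxy groups of 11 chemically different. The gain is a symmetrical commercial starting material. The demand is mono-reduction and capture of the derived cation at its methoxy-bearing terminus.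

10 to 9. The O3–Si bond is cut; the demand is silylation of a hindered, chelated enol.

9 to 7 (through 8). The oxidation level at C3 is lowered (carbonyl back to carbinol). The diosphenol arises from an alcohol oxidation and tautomerisation, with no electrophilic oxidant near the prenyl alkene.

7 to 6. The C3–O bond is cut. C3 is the only enolisable carbon of 6, so enolate hydroxylation places the future flavonol oxygen unambiguously.

6 to 3 and 4. The C2–C3 and O1–C8a bonds (flavone numbering) are cut in the hetero-Diels–Alder sense. The aldehyde carbon becomes C2, so the aryl position is fixed. A furyl carbinol ring expansion was set aside: it stops at a 6-hydroxy-2H-pyran-3(6H)-one, two electrons short of a 3-hydroxy-4-pyranone, and the extra oxidation needs halonium reagents that the prenyl alkene does not survive. The demand is a Lewis acid mild enough for the prenyl ether.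

3 to 1 and 2. The O4'–CH2 bond is cut. Alkylating first means no protecting group is ever exchanged at O4'.

## Other disconnections considered

Alternative 1: The cut runs through O1–C8a and C4a–C4; ring A comes from an aryne and the rest from 3-[4-(3-methylbut-2-enyloxy)phenyl]prop-2-ynoic acid A3.
- Forward step: fluoride would release the aryne from 4-methoxy-3,5-bis(methoxymethoxy)-2-(trimethylsilyl)phenyl trifluoromethanesulfonate A2. The carboxylate of A3 should add at the aryne carbon remote from the flanking acetal oxygen (future C8a), and the aryl anion at C4a should take the acyl group, giving ynone A1.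
- In favour: two bonds in one mild, non-oxidising operation, with a regiochemistry that follows the usual preference of 3-alkoxyarynes. The ring A oxygen pattern is bought with A2. On this structural point the alternative is better than the chosen plan, where the substituent order depends on which allylic terminus couples in step 9.
- Against: A2 is a hexasubstituted benzene needing a long regiocontrolled synthesis. A1 is still open-chain, so ring C must be closed (6-endo against 5-exo). The C3 oxygen is absent and would have to be added late with the prenyl alkene present. The acetals need acid at the end.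
- Comparison: on mechanism the polar insertion is at least the equal of the pericyclic cascade in predictability. On structure the chosen plan carries the C3 oxygen from step 3 and closes ring A onto a finished ring C. On step economy A1 needs cyclisation, C3 hydroxylation and acidic deprotection against one step after 20, and A2 is expected to cost more than the three steps to 15.

Alternative 2: Only C5–O and C7–O are cut; the skeleton, C3 oxygen included, is assembled first on a 5,7-difluoro ring A.
- Forward step: sodium 2-(trimethylsilyl)ethoxide A6 displaces both fluorides of 5,7-difluoro-6-methoxy-4'-(3-methylbut-2-enyloxy)-3-{[2-(trimethylsilyl)ethoxy]methoxy}flavone A5 by addition–elimination, ortho and para to the C4 carbonyl, giving A4. One fluoride treatment then removes three silicon-based groups.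
- In favour: no late C–C bond, a simple and individually well-understood mechanism, and the C6 methoxy group fixed in the starting arene. On mechanism the alternative is better than the chosen plan; on the end-game (one fluoride step, no acid) it is its equal.
- Against: the donor methoxy group between the fluorines lowers activation, and C5 is hindered between that group and the peri carbonyl. A strong alkoxide can also add at C2 and open ring C. The fluorinated ring A ketone behind A5 is not a stock compound, and its oxidative cyclisation with a substituent beside the phenol tends towards the five-membered isomer.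
- Comparison: on structure the two plans are equal at the end; the alternative is weaker in chemoselectivity towards the pyranone. On step economy it is comparable at best and depends on access to the fluorinated ketone, whereas the chosen plan starts from commodity materials.

Alternative 3: C4a–C4, C4–C3 and O1–C2 are cut; ring C comes from 2-iodo-4-methoxy-3,5-bis(methoxymethoxy)phenol A8, carbon monoxide A10 and 1-ethynyl-4-(3-methylbut-2-enyloxy)benzene A9.
- Forward step: a palladium-catalysed carbonylative coupling with a secondary amine should join the three components and close ring C in the 6-endo mode, giving flavone A7.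
- In favour: three bonds and a ring in one step, and A9 is one step from 3. In bonds formed per step and in convergency the alternative is better than the chosen key step.
- Against: A7 lacks the C3 oxygen, so a C3 hydroxylation must follow with the prenyl alkene present, which excludes epoxidising oxidants. A8 is a pentasubstituted arene whose carbon–iodine bond lies between two oxygens, so its regioselective iodination and a slow oxidative addition are concerns, and the five-membered closure competes. Acid is needed at the end.
- Comparison: on structure the ring A pattern is bought, which is the equal of Alternative 1 and better than the chosen plan on that one point. On mechanism the carbonylation is established but is asked to work on a hindered, electron-rich iodide. On step economy the gain of the key step is spent on the hydroxylation and the acidic deprotection after it and on A8 before it.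

Key step: step 10

Remark on the chemistry (assumption): 15 is written as the geminal chloro ether that the ketal exchange forms first; its 1,3-transposed isomer (chloride on the CH carbon) would ionise to the same oxocyclobutenyl unit and is equivalent in step 9.

## Route

Step 1
Reactants: 1 4-hydroxybenzaldehyde; 2 1-bromo-3-methylbut-2-ene
Product: 3 4-(3-methylbut-2-enyloxy)benzaldehyde
Conditions: K2CO3, DMF, 25 °C
Reagents that add atoms: none
Why: Williamson ether synthesis: the phenoxide of 1 should displace bromide from the primary allylic halide 2 by SN2 substitution. Putting the prenyl group on first removes any later exchange of protecting groups at O4', and every later reagent is chosen to spare its alkene.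

Step 2
Reactants: 3 4-(3-methylbut-2-enyloxy)benzaldehyde; 4 (E)-1-methoxy-3-(trimethylsilyloxy)buta-1,3-diene
Product: 6 2-[4-(3-methylbut-2-enyloxy)phenyl]-2,3-dihydro-4H-pyran-4-one (racemic), via silyl enol ether cycloadduct 5 (not isolated)
Conditions: ZnCl2 (0.2 equiv), THF, 25 °C; then CF3CO2H (cat.), CH2Cl2, 0 °C
Reagents that add atoms: none
Why: Lewis-acid-catalysed hetero-Diels–Alder reaction of the aldehyde C=O of 3 with the electron-rich diene 4 gives cycloadduct 5, and a trace of acid then expels methanol and the silyl group to leave enone 6. The single stereocentre (C2) forms racemic and is erased in step 4, so no control is needed.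

Step 3
Reactants: 6 2-[4-(3-methylbut-2-enyloxy)phenyl]-2,3-dihydro-4H-pyran-4-one
Product: 7 rac-(2R,3R)-3-hydroxy-2-[4-(3-methylbut-2-enyloxy)phenyl]-2,3-dihydro-4H-pyran-4-one (2,3-trans)
Conditions: NaN(SiMe3)2, THF, −78 °C; then 2-(phenylsulfonyl)-3-phenyloxaziridine, −78 °C; aq. NH4Cl
Reagents that add atoms: 2-(phenylsulfonyl)-3-phenyloxaziridine, O=S(=O)(c1ccccc1)N1OC1c1ccccc1
Why: C3 is the only sp3 α-position of 6, so the amide base at −78 °C should give the cross-conjugated sodium enolate, which the N-sulfonyloxaziridine hydroxylates (enolate oxidation by electrophilic oxygen transfer) on the face opposite the aryl group, hence 2,3-trans. An oxaziridine replaces a peracid-based Rubottom oxidation because it does not epoxidise the prenyl alkene; both stereocentres disappear in step 4.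

Step 4
Reactants: 7 rac-(2R,3R)-3-hydroxy-2-[4-(3-methylbut-2-enyloxy)phenyl]-2,3-dihydro-4H-pyran-4-one
Product: 9 3-hydroxy-2-[4-(3-methylbut-2-enyloxy)phenyl]-4H-pyran-4-one, via pyran-3,4-dione tautomer 8 (not isolated)
Conditions: (COCl)2, DMSO, CH2Cl2, −78 °C; then Et3N, −78 → 0 °C
Reagents that add atoms: none
Why: Swern oxidation should convert the α-hydroxy ketone 7 into dione 8, whose C2 hydrogen is benzylic, next to oxygen and α to the new carbonyl, so 8 enolises under the amine base to the cross-conjugated 3-hydroxy-4-pyranone 9. The conditions are neither acidic nor a source of electrophilic oxygen or halogen, so the prenyl ether is safe.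

Step 5
Reactants: 9 3-hydroxy-2-[4-(3-methylbut-2-enyloxy)phenyl]-4H-pyran-4-one
Product: 10 2-[4-(3-methylbut-2-enyloxy)phenyl]-3-(triisopropylsilyloxy)-4H-pyran-4-one
Conditions: iPr3SiOTf, 2,6-lutidine, CH2Cl2, 0 °C
Reagents that add atoms: triisopropylsilyl trifluoromethanesulfonate, CC(C)[Si](OS(=O)(=O)C(F)(F)F)(C(C)C)C(C)C
Why: Silylation of the acidic enolic hydroxyl with a silyl triflate and a hindered pyridine base. The bulky silyl ether should survive the zinc amide, the palladium coupling and 105 °C, and it falls to fluoride together with the silylethyl ether, so no acid is needed after this point.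

Step 6
Reactants: 11 dimethyl squarate (3,4-dimethoxycyclobut-3-ene-1,2-dione)
Product: 13 3,4,4-trimethoxycyclobut-2-en-1-one, via 4-hydroxycyclobutenone 12 (not isolated)
Conditions: LiAlH(OtBu)3, THF, −78 °C; then HCl/MeOH, HC(OMe)3, −78 → 20 °C
Reagents that add atoms: methanol, CO
Why: LiAlH(OtBu)3 should reduce one carbonyl group of 11 (1,2-reduction) to alcohol 12; acid then ionises the allylic C–OH bond to a two-π-electron oxocyclobutenyl cation that methanol captures at its methoxy-bearing terminus, giving ketal 13 (the ionisation that turns such alcohols into cyclobutenedione monoacetals). This desymmetrises the squarate: one methoxy group becomes a ketal oxygen that stays as O6–Me, and the other is the only vinylogous ester oxygen.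

Step 7
Reactants: 13 3,4,4-trimethoxycyclobut-2-en-1-one
Product: 14 4,4-dimethoxy-3-[2-(trimethylsilyl)ethoxy]cyclobut-2-en-1-one
Conditions: Me3SiCH2CH2OH (3 equiv), NaH (0.1 equiv), 4 Å sieves, THF, 0 → 25 °C
Reagents that add atoms: 2-(trimethylsilyl)ethanol, C[Si](C)(C)CCO
Why: Alkoxide-catalysed alkoxy exchange of a vinylogous ester by conjugate addition–elimination at C3; the ketal methoxy groups are inert to alkoxide, so only the oxygen that becomes O7 is exchanged. Excess alcohol and uptake of methanol by the sieves drive the equilibrium.

Step 8
Reactants: 14 4,4-dimethoxy-3-[2-(trimethylsilyl)ethoxy]cyclobut-2-en-1-one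
Product: 15 4-chloro-4-methoxy-3-[2-(trimethylsilyl)ethoxy]cyclobut-2-en-1-one (racemic)
Conditions: AcCl, ZnCl2 (1 mol%), CH2Cl2, 0 → 20 °C; evaporate, use crude
Reagents that add atoms: acetyl chloride, CC(Cl)=O
Why: ZnCl2-catalysed exchange between a ketal and an acyl chloride, the standard route to α-chloro ethers, should replace one ketal methoxy group by chloride and release methyl acetate. 15 is the allylic chloride needed in step 9 and is used at once because it ionises easily.

Step 9
Reactants: 10 2-[4-(3-methylbut-2-enyloxy)phenyl]-3-(triisopropylsilyloxy)-4H-pyran-4-one; 15 4-chloro-4-methoxy-3-[2-(trimethylsilyl)ethoxy]cyclobut-2-en-1-one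
Product: 17 2-methoxy-4-{4-oxo-6-[4-(3-methylbut-2-enyloxy)phenyl]-5-(triisopropylsilyloxy)-4H-pyran-2-yl}-3-[2-(trimethylsilyl)ethoxy]cyclobut-2-en-1-one (racemic), via pyranonylzinc chloride 16 (not isolated)
Conditions: TMPZnCl·LiCl, THF, 25 °C; then 15, Pd(PPh3)4 (5 mol%), THF, 0 → 25 °C; cold aq. NH4Cl wash
Reagents that add atoms: none
Why: TMPZnCl·LiCl should remove the C–H beside the ring oxygen of 10 (the most acidic site; the other free position lies beside the carbonyl), giving 16 without touching the silyl ether or the prenyl group. Oxidative addition of zerovalent palladium to the ionisable chloro ether 15 gives an η3-oxocyclobutenyl palladium species, and Negishi coupling should form the C–C bond at its unsubstituted terminus, which avoids a quaternary centre and keeps the dialkoxy enone conjugated; this places H on the future C8, the silylethoxy group on C7 and OMe on C6. The new sp3 centre is racemic and uncontrolled, and it is erased in step 10.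

Step 10
Reactants: 17 2-methoxy-4-{4-oxo-6-[4-(3-methylbut-2-enyloxy)phenyl]-5-(triisopropylsilyloxy)-4H-pyran-2-yl}-3-[2-(trimethylsilyl)ethoxy]cyclobut-2-en-1-one
Product: 20 5-hydroxy-6-methoxy-4'-(3-methylbut-2-enyloxy)-7-[2-(trimethylsilyl)ethoxy]-3-(triisopropylsilyloxy)flavone, via vinylketene 18 (not isolated), via ring A dienone 19 (not isolated)
Conditions: PhMe (0.02 M), 105 °C, Ar
Reagents that add atoms: none
Why: Heating 17 should trigger conrotatory 4π opening of the C1–C4 bond of the cyclobutenone to vinylketene 18; the opening is reversible, so the isomer in which the pyranone has rotated inward (ketene and pyranone cis on the new double bond) is replenished as it is consumed. In 18 the ketene C=C, the enol-ether C=C and the pyranone C8a=C4a bond form a hexatriene, and disrotatory 6π electrocyclisation joins the electrophilic ketene carbon to the nucleophilic α-carbon C4a, giving dienone 19. 19 holds its C4a hydrogen between two carbonyl groups and should enolise at once to the C5 phenol 20, which is held by a hydrogen bond to the C4 carbonyl. The closest known reaction type is the thermal benzannulation of 4-aryl-, 4-heteroaryl- and 4-alkenylcyclobutenones through dienylketenes; the pyranone enters as the alkenyl partner. One ring (ring A) is closed, by 6π electrocyclisation, and no stereocentre remains: the racemic centre of 17 becomes the planar C8 and the transient C4a centre of 19 is lost on tautomerisation. Site selectivity is structural, since C4a is the only carbon that can complete a six-membered ring with the ketene carbon (the other neighbour of C8a is O1), and the order C5–OH, C6–OMe, C7–OR, C8–H is fixed by the cyclobutenone. The selectivity that must be won is kinetic, closure against bimolecular acylation by the ketene, and high dilution in a dry non-nucleophilic solvent, with the amine and zinc salts of step 9 washed out, is meant to secure it.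

Step 11
Reactants: 20 5-hydroxy-6-methoxy-4'-(3-methylbut-2-enyloxy)-7-[2-(trimethylsilyl)ethoxy]-3-(triisopropylsilyloxy)flavone
Product: 22 3,5,7-trihydroxy-6-methoxy-4'-(3-methylbut-2-enyloxy)flavone, via 7-silylethyl flavonol 21 (not isolated)
Conditions: Bu4NF, THF, 25 → 60 °C, Ar; aq. NH4Cl
Reagents that add atoms: none
Why: Fluoride should cleave the O3–Si bond at 25 °C to give 21 and, on warming, attack the silicon of the 2-(trimethylsilyl)ethyl ether, whose β-elimination releases ethene and the O7 phenoxide, a good leaving group because it is a vinylogous carboxylate of the C4 carbonyl (silyl ether cleavage and fluoride-induced fragmentation). No acid, oxidant or hydrogenation catalyst is involved, so the prenyl ether is untouched, and air is excluded because the flavonol anion is oxidised by oxygen.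

## Compound list

1 | 4-hydroxybenzaldehyde | O=Cc1ccc(O)cc1 | starting material
2 | 1-bromo-3-methylbut-2-ene (prenyl bromide) | CC(C)=CCBr | starting material
3 | 4-(3-methylbut-2-enyloxy)benzaldehyde | CC(C)=CCOc1ccc(C=O)cc1 | intermediate
4 | (E)-1-methoxy-3-(trimethylsilyloxy)buta-1,3-diene | CO/C=C/C(=C)O[Si](C)(C)C | starting material
5 | 2-methoxy-6-[4-(3-methylbut-2-enyloxy)phenyl]-4-(trimethylsilyloxy)-5,6-dihydro-2H-pyran (racemic, both C2 epimers) | COC1C=C(O[Si](C)(C)C)CC(c2ccc(OCC=C(C)C)cc2)O1 | intermediate (not isolated)
6 | 2-[4-(3-methylbut-2-enyloxy)phenyl]-2,3-dihydro-4H-pyran-4-one (racemic) | O=C1C=COC(c2ccc(OCC=C(C)C)cc2)C1 | intermediate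
7 | rac-(2R,3R)-3-hydroxy-2-[4-(3-methylbut-2-enyloxy)phenyl]-2,3-dihydro-4H-pyran-4-one (2,3-trans; one enantiomer drawn) | O=C1C=CO[C@H](c2ccc(OCC=C(C)C)cc2)[C@H]1O | intermediate
8 | 2-[4-(3-methylbut-2-enyloxy)phenyl]-2H-pyran-3,4-dione (racemic) | O=C1C=COC(c2ccc(OCC=C(C)C)cc2)C1=O | intermediate (not isolated)
9 | 3-hydroxy-2-[4-(3-methylbut-2-enyloxy)phenyl]-4H-pyran-4-one | CC(C)=CCOc1ccc(cc1)-c1occc(=O)c1O | intermediate
10 | 2-[4-(3-methylbut-2-enyloxy)phenyl]-3-(triisopropylsilyloxy)-4H-pyran-4-one | CC(C)=CCOc1ccc(cc1)-c1occc(=O)c1O[Si](C(C)C)(C(C)C)C(C)C | intermediate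
11 | dimethyl squarate (3,4-dimethoxycyclobut-3-ene-1,2-dione) | COC1=C(OC)C(=O)C1=O | starting material
12 | 4-hydroxy-2,3-dimethoxycyclobut-2-en-1-one (racemic) | COC1=C(OC)C(O)C1=O | intermediate (not isolated)
13 | 3,4,4-trimethoxycyclobut-2-en-1-one | COC1=CC(=O)C1(OC)OC | intermediate
14 | 4,4-dimethoxy-3-[2-(trimethylsilyl)ethoxy]cyclobut-2-en-1-one | COC1(OC)C(=O)C=C1OCC[Si](C)(C)C | intermediate
15 | 4-chloro-4-methoxy-3-[2-(trimethylsilyl)ethoxy]cyclobut-2-en-1-one (racemic) | COC1(Cl)C(=O)C=C1OCC[Si](C)(C)C | intermediate
16 | chloro{4-oxo-6-[4-(3-methylbut-2-enyloxy)phenyl]-5-(triisopropylsilyloxy)-4H-pyran-2-yl}zinc (as its LiCl complex) | CC(C)=CCOc1ccc(cc1)-c1oc([Zn]Cl)cc(=O)c1O[Si](C(C)C)(C(C)C)C(C)C | intermediate (not isolated)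
17 | 2-methoxy-4-{4-oxo-6-[4-(3-methylbut-2-enyloxy)phenyl]-5-(triisopropylsilyloxy)-4H-pyran-2-yl}-3-[2-(trimethylsilyl)ethoxy]cyclobut-2-en-1-one (racemic) | COC1=C(OCC[Si](C)(C)C)C(c2cc(=O)c(O[Si](C(C)C)(C(C)C)C(C)C)c(-c3ccc(OCC=C(C)C)cc3)o2)C1=O | intermediate
18 | (3E)-2-methoxy-4-{4-oxo-6-[4-(3-methylbut-2-enyloxy)phenyl]-5-(triisopropylsilyloxy)-4H-pyran-2-yl}-3-[2-(trimethylsilyl)ethoxy]buta-1,3-dien-1-one (pyranone cis to the ketene) | O=C=C(OC)/C(OCC[Si](C)(C)C)=C\c1cc(=O)c(O[Si](C(C)C)(C(C)C)C(C)C)c(-c2ccc(OCC=C(C)C)cc2)o1 | intermediate (not isolated)
19 | 6-methoxy-2-[4-(3-methylbut-2-enyloxy)phenyl]-7-[2-(trimethylsilyl)ethoxy]-3-(triisopropylsilyloxy)-4aH-chromene-4,5-dione (racemic) | COC1=C(OCC[Si](C)(C)C)C=C2OC(c3ccc(OCC=C(C)C)cc3)=C(O[Si](C(C)C)(C(C)C)C(C)C)C(=O)C2C1=O | intermediate (not isolated)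
20 | 5-hydroxy-6-methoxy-4'-(3-methylbut-2-enyloxy)-7-[2-(trimethylsilyl)ethoxy]-3-(triisopropylsilyloxy)flavone | COc1c(OCC[Si](C)(C)C)cc2oc(-c3ccc(OCC=C(C)C)cc3)c(O[Si](C(C)C)(C(C)C)C(C)C)c(=O)c2c1O | intermediate
21 | 3,5-dihydroxy-6-methoxy-4'-(3-methylbut-2-enyloxy)-7-[2-(trimethylsilyl)ethoxy]flavone | COc1c(OCC[Si](C)(C)C)cc2oc(-c3ccc(OCC=C(C)C)cc3)c(O)c(=O)c2c1O | intermediate (not isolated)
22 | 3,5,7-trihydroxy-6-methoxy-4'-(3-methylbut-2-enyloxy)flavone | COc1c(O)cc2oc(-c3ccc(OCC=C(C)C)cc3)c(O)c(=O)c2c1O | target

## Step count and least certain steps

Total step count: 11. Longest linear sequence: 8 steps (1 to 5, then 9, 10 and 11); the three-step squarate branch (6 to 8) joins at step 9.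

Step 10 (key step). The closure passes through the non-aromatic dienone 19 and only the inward-rotated ketene can close. The most likely failure is therefore consumption of the ketene by bimolecular acylation (dimerisation, adventitious nucleophiles) before it cyclises.
Fallback, an ionic closure of the same bond, setting out from 17 and coming back at 22:
- LiOH in aqueous THF at 0 °C should add to the ring carbonyl and break the C1–C4 bond, with the pyranone stabilising the carbanion. This gives (2Z)-2-methoxy-4-{4-oxo-6-[4-(3-methylbut-2-enyloxy)phenyl]-5-(triisopropylsilyloxy)-4H-pyran-2-yl}-3-[2-(trimethylsilyl)ethoxy]but-2-enoic acid F1, in which the carboxyl and pyranonylmethyl groups are held cis.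
- Cyclodehydration with Ac2O and NaOAc at 100 °C (the ring closure of the Stobbe benzannulation) should acylate C4a, aromatise and acetylate the new phenol. This gives 5-acetoxy-6-methoxy-4'-(3-methylbut-2-enyloxy)-7-[2-(trimethylsilyl)ethoxy]-3-(triisopropylsilyloxy)flavone F2.
- Any loss of the O3 silyl group on the way is harmless, because that oxygen is then acetylated. Bu4NF under the conditions of step 11 should remove the acyl and silicon groups together and rejoin the route at 22.

Step 9. 15 may ionise ahead of palladium. The zinc reagent, or ZnCl2 acting as a Lewis acid, then meets a free oxocyclobutenyl cation and bonds at its methoxy-bearing terminus, or the cation loses an O-alkyl group. Bond formation at the wrong allylic terminus would lead to an 8-methoxy isomer after step 10.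
Fallback, setting out from 10 (through 16) and coming back at 20:
- 16 is quenched with Bu3SnCl to give 2-[4-(3-methylbut-2-enyloxy)phenyl]-6-(tributylstannyl)-3-(triisopropylsilyloxy)-4H-pyran-4-one F3, isolated free of amine and zinc salts.
- Stille coupling of F3 with 15 (PdCl2(PhCN)2, tri(2-furyl)phosphine, dioxane, 50 then 100 °C) is the established way of joining 4-chlorocyclobutenones to heteroaryl groups. A stannane does not react with the chloride without palladium.
- At 100 °C the coupled cyclobutenone should open and close as it forms, so 20 is reached without isolating 17.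

Step 8. The ionised chloro ether may be dealkylated, by chloride attack on the O-methyl group or by fragmentation of the silylethyl group under ZnCl2. That would give a cyclobutenedione in place of an allylic chloride.
Fallback, making the secondary chloride without a Lewis acid, setting out from 12 and coming back at 17:
- 12 is isolated after an aqueous work-up of the reduction and silylated (Et3SiCl, imidazole) to 2,3-dimethoxy-4-(triethylsilyloxy)cyclobut-2-en-1-one F4.
- Alkoxide-catalysed exchange as in step 7 (only the C3 methoxy group is a vinylogous ester oxygen) gives 2-methoxy-4-(triethylsilyloxy)-3-[2-(trimethylsilyl)ethoxy]cyclobut-2-en-1-one F5.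
- HF·pyridine at 0 °C frees 4-hydroxy-2-methoxy-3-[2-(trimethylsilyl)ethoxy]cyclobut-2-en-1-one F6.
- An Appel reaction (PPh3, CCl4) gives 4-chloro-2-methoxy-3-[2-(trimethylsilyl)ethoxy]cyclobut-2-en-1-one F7, which enters step 9 in place of 15 and leads to the same 17.

Step 7. The exchange may stay incomplete, since only excess alcohol drives the equilibrium, or alkoxide may attack the strained ketone and cleave the ring.
Fallback, setting out from 13 and coming back at 14:
- Saponification of the vinylogous ester (NaOH, aqueous THF, 0 °C) gives, after acidification, 3-hydroxy-4,4-dimethoxycyclobut-2-en-1-one F8, the enol of a symmetrical 1,3-dione.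
- Mitsunobu O-alkylation with 2-(trimethylsilyl)ethanol (PPh3, diisopropyl azodicarboxylate) gives 14 whichever oxygen reacts.

Step 3. The enolate may expel the ring oxygen (ring opening by an E1cB path) or add to the sulfonimine by-product.
Fallback, a cross-coupling that replaces steps 1 to 5, setting out from 2 and coming back at 10:
- Commercial 3-hydroxy-4H-pyran-4-one is brominated beside the enolic hydroxyl (N-bromosuccinimide) to 2-bromo-3-hydroxy-4H-pyran-4-one F9.
- Silylation (iPr3SiOTf, 2,6-lutidine) gives 2-bromo-3-(triisopropylsilyloxy)-4H-pyran-4-one F10.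
- Suzuki coupling (PdCl2(dppf), K3PO4, aqueous dioxane) with 4,4,5,5-tetramethyl-2-[4-(3-methylbut-2-enyloxy)phenyl]-1,3,2-dioxaborolane F11 gives 10. F11 is made from commercial 4-hydroxyphenylboronic acid pinacol ester and 2 (K2CO3, DMF).

## Further compounds

F1 | step 10 | (2Z)-2-methoxy-4-{4-oxo-6-[4-(3-methylbut-2-enyloxy)phenyl]-5-(triisopropylsilyloxy)-4H-pyran-2-yl}-3-[2-(trimethylsilyl)ethoxy]but-2-enoic acid | OC(=O)/C(OC)=C(/OCC[Si](C)(C)C)Cc1cc(=O)c(O[Si](C(C)C)(C(C)C)C(C)C)c(-c2ccc(OCC=C(C)C)cc2)o1
F2 | step 10 | 5-acetoxy-6-methoxy-4'-(3-methylbut-2-enyloxy)-7-[2-(trimethylsilyl)ethoxy]-3-(triisopropylsilyloxy)flavone | COc1c(OCC[Si](C)(C)C)cc2oc(-c3ccc(OCC=C(C)C)cc3)c(O[Si](C(C)C)(C(C)C)C(C)C)c(=O)c2c1OC(C)=O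
F3 | step 9 | 2-[4-(3-methylbut-2-enyloxy)phenyl]-6-(tributylstannyl)-3-(triisopropylsilyloxy)-4H-pyran-4-one | CCCC[Sn](CCCC)(CCCC)c1cc(=O)c(O[Si](C(C)C)(C(C)C)C(C)C)c(-c2ccc(OCC=C(C)C)cc2)o1
F4 | step 8 | 2,3-dimethoxy-4-(triethylsilyloxy)cyclobut-2-en-1-one (racemic) | COC1=C(OC)C(O[Si](CC)(CC)CC)C1=O
F5 | step 8 | 2-methoxy-4-(triethylsilyloxy)-3-[2-(trimethylsilyl)ethoxy]cyclobut-2-en-1-one (racemic) | COC1=C(OCC[Si](C)(C)C)C(O[Si](CC)(CC)CC)C1=O
F6 | step 8 | 4-hydroxy-2-methoxy-3-[2-(trimethylsilyl)ethoxy]cyclobut-2-en-1-one (racemic) | COC1=C(OCC[Si](C)(C)C)C(O)C1=O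
F7 | step 8 | 4-chloro-2-methoxy-3-[2-(trimethylsilyl)ethoxy]cyclobut-2-en-1-one (racemic) | COC1=C(OCC[Si](C)(C)C)C(Cl)C1=O
F8 | step 7 | 3-hydroxy-4,4-dimethoxycyclobut-2-en-1-one | COC1(OC)C(=O)C=C1O
F9 | step 3 | 2-bromo-3-hydroxy-4H-pyran-4-one | O=c1ccoc(Br)c1O
F10 | step 3 | 2-bromo-3-(triisopropylsilyloxy)-4H-pyran-4-one | CC(C)[Si](Oc1c(Br)occc1=O)(C(C)C)C(C)C
F11 | step 3 | 4,4,5,5-tetramethyl-2-[4-(3-methylbut-2-enyloxy)phenyl]-1,3,2-dioxaborolane | CC(C)=CCOc1ccc(cc1)B1OC(C)(C)C(C)(C)O1
A1 | alternative 1 | 1-[2-hydroxy-5-methoxy-4,6-bis(methoxymethoxy)phenyl]-3-[4-(3-methylbut-2-enyloxy)phenyl]prop-2-yn-1-one | COCOc1cc(O)c(C(=O)C#Cc2ccc(OCC=C(C)C)cc2)c(OCOC)c1OC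
A2 | alternative 1 | 4-methoxy-3,5-bis(methoxymethoxy)-2-(trimethylsilyl)phenyl trifluoromethanesulfonate | COCOc1cc(OS(=O)(=O)C(F)(F)F)c([Si](C)(C)C)c(OCOC)c1OC
A3 | alternative 1 | 3-[4-(3-methylbut-2-enyloxy)phenyl]prop-2-ynoic acid | OC(=O)C#Cc1ccc(OCC=C(C)C)cc1
A4 | alternative 2 | 6-methoxy-4'-(3-methylbut-2-enyloxy)-5,7-bis[2-(trimethylsilyl)ethoxy]-3-{[2-(trimethylsilyl)ethoxy]methoxy}flavone | C[Si](C)(C)CCOCOc1c(-c2ccc(OCC=C(C)C)cc2)oc2cc(OCC[Si](C)(C)C)c(OC)c(OCC[Si](C)(C)C)c2c1=O
A5 | alternative 2 | 5,7-difluoro-6-methoxy-4'-(3-methylbut-2-enyloxy)-3-{[2-(trimethylsilyl)ethoxy]methoxy}flavone | C[Si](C)(C)CCOCOc1c(-c2ccc(OCC=C(C)C)cc2)oc2cc(F)c(OC)c(F)c2c1=O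
A6 | alternative 2 | sodium 2-(trimethylsilyl)ethoxide | [Na+].[O-]CC[Si](C)(C)C
A7 | alternative 3 | 6-methoxy-5,7-bis(methoxymethoxy)-4'-(3-methylbut-2-enyloxy)flavone | COCOc1cc2oc(-c3ccc(OCC=C(C)C)cc3)cc(=O)c2c(OCOC)c1OC
A8 | alternative 3 | 2-iodo-4-methoxy-3,5-bis(methoxymethoxy)phenol | COCOc1cc(O)c(I)c(OCOC)c1OC
A9 | alternative 3 | 1-ethynyl-4-(3-methylbut-2-enyloxy)benzene | C#Cc1ccc(OCC=C(C)C)cc1
A10 | alternative 3 | carbon monoxide | [C-]#[O+]
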